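The tricycle is unravelled across the ring-fusion bond C7–C12 and the C6–C15 bond (chain numbering from the lactone carbonyl C1). Ring A is read as the four-carbon bridge C8–C11, with its Z C9=C10 alkene, of a 1,7,9-decatriene, and ring B, with C13=C14 opposite C6–C7, as the cyclohexene of its cycloaddition. The key step is a transannular Diels–Alder reaction of a 22-membered macrolactone: the C6=C7 enone and the C12–C15 (E,E)-diene close ring A last, together with ring B, contract the macrocycle to the 14-membered lactone and set C6, C7, C12 and C15 at once. A Stille macrocyclisation creates the diene and so arms this precursor.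

Key step: step 18

Numbering used below: C1 lactone carbonyl, C2 (Me), C3 ketone, C4, C5 enol carbon, C6, C7, C8–C11 (ring A, methyl on C10), C12, C13=C14, C15, C16 (Me), C17–C20 (Z,Z-diene), C21 (Me, lactone oxygen). Ring A is C7–C12 and ring B is C6, C7, C12–C15. In this numbering the target is 2S,6R,7S,12R,15R,16S,21R.

Assumption: C2, acidic between the lactone and C3 carbonyls, is carried as an epimeric mixture and set last by equilibration of the rigid tricycle, the 2S epimer drawn being taken as the more stable one; the minor epimer is separable and can be resubmitted.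

Remark: the 1,3-diketone of 25 and 26 is written in the diketo form although it should be largely enolised; the target is written as its C5 enol.

Step 1
Reactants: 1 methyl (R)-3-hydroxy-2-methylpropanoate
Product: 2 methyl (R)-3-[(tert-butyldimethylsilyl)oxy]-2-methylpropanoate
Conditions: TBSCl, imidazole, CH2Cl2, 0 °C → rt
Reagents that add atoms: tert-butyldimethylsilyl chloride, CC(C)(C)[Si](C)(C)Cl
Why: imidazole-promoted silylation of the primary alcohol masks the future C15 hydroxyl, and the C16 stereocentre, taken from the chiral pool, is not touched.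

Step 2
Reactants: 2 methyl (R)-3-[(tert-butyldimethylsilyl)oxy]-2-methylpropanoate
Product: 4 (S)-tert-butyldimethyl[(2-methylbut-3-yn-1-yl)oxy]silane, via aldehyde 3 (not isolated)
Conditions: i-Bu2AlH (DIBAL-H, 1.05 equiv), CH2Cl2, −78 °C; then MeOH, K2CO3, dimethyl (1-diazo-2-oxopropyl)phosphonate, −78 °C → rt
Reagents that add atoms: dimethyl (1-diazo-2-oxopropyl)phosphonate (Ohira–Bestmann reagent), CC(=O)C(=[N+]=[N-])P(=O)(OC)OC
Why: partial ester reduction through the stable aluminium hemiacetal gives aldehyde 3, which undergoes Seyferth–Gilbert homologation with the Ohira–Bestmann reagent in the same flask under mildly basic conditions that should preserve the α-stereocentre (C16).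

Step 3
Reactants: 5 (R)-but-3-yn-2-ol
Product: 6 (R)-4-bromobut-3-yn-2-ol
Conditions: NBS, AgNO3 (10 mol %), acetone, rt, dark
Reagents that add atoms: N-bromosuccinimide, O=C1CCC(=O)N1Br
Why: silver-catalysed electrophilic bromination of the terminal alkyne, in which the carbinol centre (C21) is not involved.

Step 4
Reactants: 4 (S)-tert-butyldimethyl[(2-methylbut-3-yn-1-yl)oxy]silane; 6 (R)-4-bromobut-3-yn-2-ol
Product: 7 (2R,7S)-8-[(tert-butyldimethylsilyl)oxy]-7-methylocta-3,5-diyn-2-ol
Conditions: CuCl (5 mol %), NH2OH·HCl, n-BuNH2, H2O/Et2O, 0 °C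
Reagents that add atoms: none
Why: Cadiot–Chodkiewicz heterocoupling of a terminal alkyne with a 1-bromoalkyne gives the unsymmetrical 1,3-diyne (C17–C20) without touching either stereocentre.

Step 5
Reactants: 7 (2R,7S)-8-[(tert-butyldimethylsilyl)oxy]-7-methylocta-3,5-diyn-2-ol
Product: 8 (2R,3Z,5Z,7S)-8-[(tert-butyldimethylsilyl)oxy]-7-methylocta-3,5-dien-2-ol
Conditions: Zn dust activated with Cu(OAc)2 and AgNO3, MeOH/H2O (1:1), 40 °C
Reagents that add atoms: none
Why: Boland reduction, in which activated zinc reduces conjugated alkynes by electron transfer and protonation on the metal surface with cis delivery, should give the (17Z,19Z)-diene and stop at the alkene stage.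

Step 6
Reactants: 8 (2R,3Z,5Z,7S)-8-[(tert-butyldimethylsilyl)oxy]-7-methylocta-3,5-dien-2-ol; 9 ethyl 2-methyl-3-oxobutanoate
Product: 10 (2R,3Z,5Z,7S)-8-[(tert-butyldimethylsilyl)oxy]-7-methylocta-3,5-dien-2-yl 2-methyl-3-oxobutanoate (C2 epimers)
Conditions: 9 (3 equiv), DMAP (0.3 equiv), 4 Å molecular sieves, toluene, 110 °C
Reagents that add atoms: none
Why: DMAP-catalysed transesterification of a β-keto ester (through the acylketene) acylates the secondary allylic alcohol with retention at C21 and brings in C1–C4 with the C2 methyl, well below the temperature of a thermal Carroll rearrangement.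

Step 7
Reactants: 10 (2R,3Z,5Z,7S)-8-[(tert-butyldimethylsilyl)oxy]-7-methylocta-3,5-dien-2-yl 2-methyl-3-oxobutanoate
Product: 11 (2R,3Z,5Z,7S)-8-hydroxy-7-methylocta-3,5-dien-2-yl 2-methyl-3-oxobutanoate (C2 epimers)
Conditions: HF·pyridine, pyridine, THF, 0 °C → rt
Reagents that add atoms: none
Why: fluoride-mediated desilylation of the primary TBS ether under buffered conditions should leave the allylic β-keto ester and the Z,Z-diene intact.

Step 8
Reactants: 11 (2R,3Z,5Z,7S)-8-hydroxy-7-methylocta-3,5-dien-2-yl 2-methyl-3-oxobutanoate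
Product: 12 (2R,3Z,5Z,7S)-7-methyl-8-oxoocta-3,5-dien-2-yl 2-methyl-3-oxobutanoate (C2 epimers)
Conditions: Dess–Martin periodinane (1.2 equiv), NaHCO3, CH2Cl2, 0 °C; used at once
Reagents that add atoms: none
Why: Dess–Martin oxidation under buffered, non-basic conditions should give the α-methyl β,γ-unsaturated aldehyde without epimerisation at C16 or migration of the alkene.

Step 9
Reactants: 12 (2R,3Z,5Z,7S)-7-methyl-8-oxoocta-3,5-dien-2-yl 2-methyl-3-oxobutanoate
Product: 13 (2R,3Z,5Z,7S,8E)-9-iodo-7-methylnona-3,5,8-trien-2-yl 2-methyl-3-oxobutanoate (C2 epimers)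
Conditions: CrCl2 (8 equiv), CHI3 (3 equiv), THF/1,4-dioxane, 0 °C → rt
Reagents that add atoms: iodoform, IC(I)I
Why: Takai olefination, in which the geminal dichromium carbenoid adds to the aldehyde and eliminates to the (E)-vinyl iodide (C14=C15), is non-basic and aldehyde-selective, so C16 and the ketone should survive.

Step 10
Reactants: 14 but-3-enoic acid; 15 2-methylprop-2-en-1-ol
Product: 16 2-methylallyl but-3-enoate
Conditions: DCC (1.1 equiv), DMAP (5 mol %), CH2Cl2, 0 °C
Reagents that add atoms: none
Why: Steglich esterification at low temperature with little DMAP, to avoid isomerisation to the crotonate.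

Step 11
Reactants: 16 2-methylallyl but-3-enoate
Product: 17 5-methyl-3,6-dihydro-2H-pyran-2-one
Conditions: (H2IMes)(PCy3)Cl2Ru=CHPh (second-generation Grubbs catalyst, 5 mol %), 1,4-benzoquinone (10 mol %), CH2Cl2 (0.01 M), 40 °C
Reagents that add atoms: none
Why: ring-closing metathesis to a six-membered lactone enforces the Z geometry of the trisubstituted C9=C10 alkene, and benzoquinone suppresses hydride-mediated migration into conjugation.

Step 12
Reactants: 17 5-methyl-3,6-dihydro-2H-pyran-2-one
Product: 18 5-methyl-3,6-dihydro-2H-pyran-2-ol (racemic lactol)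
Conditions: i-Bu2AlH (1.1 equiv), CH2Cl2, −78 °C
Reagents that add atoms: none
Why: low-temperature hydride reduction of a lactone stops at the lactol through the stable tetrahedral aluminate, and the lactol masks the labile β,γ-unsaturated aldehyde (C7).

Step 13
Reactants: 18 5-methyl-3,6-dihydro-2H-pyran-2-ol; 19 N-methoxy-N-methyl-2-(triphenylphosphoranylidene)acetamide
Product: 20 (2E,5Z)-7-hydroxy-N-methoxy-N,6-dimethylhepta-2,5-dienamide
Conditions: 19 (1.3 equiv), PhCO2H (cat.), toluene, 70 °C
Reagents that add atoms: none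
Why: Wittig reaction of the open-chain aldehyde form of the lactol with the stabilised amide ylide gives the (E)-enamide (C6=C7) under neutral conditions, and the weakly electrophilic Weinreb enamide should resist oxa-Michael closure by the liberated C11 hydroxyl.

Step 14
Reactants: 20 (2E,5Z)-7-hydroxy-N-methoxy-N,6-dimethylhepta-2,5-dienamide
Product: 21 (2E,5Z)-7-bromo-N-methoxy-N,6-dimethylhepta-2,5-dienamide
Conditions: CBr4, PPh3, CH2Cl2, −20 → 0 °C
Reagents that add atoms: carbon tetrabromide, BrC(Br)(Br)Br
Why: Appel bromination proceeds by SN2 displacement of the alkoxyphosphonium ion and should give the primary allylic bromide without transposition or loss of the Z geometry.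

Step 15
Reactants: 21 (2E,5Z)-7-bromo-N-methoxy-N,6-dimethylhepta-2,5-dienamide; 22 (E)-1,2-bis(tributylstannyl)ethene
Product: 23 (2E,5Z,8E)-N-methoxy-N,6-dimethyl-9-(tributylstannyl)nona-2,5,8-trienamide
Conditions: 22 (3 equiv), Pd2(dba)3 (2.5 mol %), tri(2-furyl)phosphine (10 mol %), THF, 50 °C
Reagents that add atoms: none
Why: Stille coupling of an allylic bromide with a vinylstannane at the less hindered allyl terminus, with an excess of the symmetrical distannane to ensure mono-coupling, leaves the (E)-vinylstannane (C12=C13) for the macrocyclisation.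

Step 16
Reactants: 13 (2R,3Z,5Z,7S,8E)-9-iodo-7-methylnona-3,5,8-trien-2-yl 2-methyl-3-oxobutanoate; 23 (2E,5Z,8E)-N-methoxy-N,6-dimethyl-9-(tributylstannyl)nona-2,5,8-trienamide
Product: 25 (2R,3Z,5Z,7S,8E)-9-iodo-7-methylnona-3,5,8-trien-2-yl (6E,9Z,12E)-2,10-dimethyl-3,5-dioxo-13-(tributylstannyl)trideca-6,9,12-trienoate (C2 epimers), via dilithium dianion 24 (not isolated)
Conditions: LiN(i-Pr)2 (LDA, 2.2 equiv to 13), THF, −78 → −40 °C; 23 (0.8 equiv), −78 → −40 °C; AcOH, −78 °C
Reagents that add atoms: none
Why: Claisen-type acylation of the 1,3-dicarbonyl dianion at its γ-carbon (C4) by the Weinreb amide, whose chelated tetrahedral adduct prevents over-addition and proton quench of the dianion, run cold to suppress Carroll rearrangement of the allylic ester dianion and dehydroiodination.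

Step 17
Reactants: 25 (2R,3Z,5Z,7S,8E)-9-iodo-7-methylnona-3,5,8-trien-2-yl (6E,9Z,12E)-2,10-dimethyl-3,5-dioxo-13-(tributylstannyl)trideca-6,9,12-trienoate
Product: 26 (7E,10Z,13E,15E,17R,18Z,20Z,22R)-3,11,17,22-tetramethyl-1-oxacyclodocosa-7,10,13,15,18,20-hexaene-2,4,6-trione (C3 epimers; ring C17 and C22 are C16 and C21 of the target)
Conditions: Pd2(dba)3 (20 mol %), AsPh3 (80 mol %), degassed DMF/THF, rt, syringe-pump addition (final 0.5 mM), dark; kept at or below rt and taken on directly
Reagents that add atoms: none
Why: Stille macrocyclisation under high dilution joins C13 to C14 with retention of both alkene geometries, closing the 22-membered ring and creating the (12E,14E)-diene only now, so that no cycloaddition can precede macrocyclisation, while phosphine-free zerovalent palladium should add to the vinyl iodide much faster than it ionises the secondary allylic ester.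

Step 18
Reactants: 26 (7E,10Z,13E,15E,17R,18Z,20Z,22R)-3,11,17,22-tetramethyl-1-oxacyclodocosa-7,10,13,15,18,20-hexaene-2,4,6-trione
Product: 28 target macrolide (2S,6R,7S,12R,15R,16S,21R), via C2-epimeric cycloadduct 27 (not isolated)
Conditions: degassed toluene (2 mM), BHT (cat.), 60 °C, dark; then Et3N (1 equiv), CH2Cl2, rt; minor C2 epimer separated and resubmitted to Et3N
Reagents that add atoms: none
Why: A concerted, asynchronous, suprafacial [4+2] cycloaddition takes place across the macrocycle between the C6=C7 enone (activated by the C5 carbonyl of the chelated 1,3-diketone) and the C12=C13–C14=C15 diene; the closest known reaction type is the transannular Diels–Alder reaction of macrocyclic trienones, the ring-constrained form of the 1,7,9-decatrien-3-one cycloaddition. Ring A closes through the C7–C12 bond as the six-membered ring spanned by the C8–C11 bridge, whose Z C9=C10 alkene holds the two termini together, ring B closes as the cycloaddition cyclohexene (C6–C15 and C7–C12, new alkene C13=C14), and the 22-membered lactone contracts to the 14-membered one. The trans relationship of C6 and C7 follows from the E-enone and the cis relationship of the C12 and C15 substituents from the E,E-diene, while the trans ring fusion and the cis relationship of C5 and C16 follow from the endo orientation of the C5 carbonyl with the C8–C11 bridge exo. The absolute sense is controlled by C16: its hydrogen eclipses the diene plane (allylic strain), the C17 arm is held on the dienophile face because it is tied to C5 through the lactone, and the methyl group points away, which should give 6R,7S,12R,15R. The step needs periselectivity (the Z,Z-diene cannot reach an s-cis geometry and C9=C10 is unactivated), endo selectivity and π-facial selectivity, all of which the macrocyclic constraint should reinforce. C2 is then equilibrated by triethylamine through the enol to the 2S epimer.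

Compound list
1 | methyl (R)-3-hydroxy-2-methylpropanoate | COC(=O)[C@H](C)CO | starting material
2 | methyl (R)-3-[(tert-butyldimethylsilyl)oxy]-2-methylpropanoate | COC(=O)[C@H](C)CO[Si](C)(C)C(C)(C)C | intermediate
3 | (R)-3-[(tert-butyldimethylsilyl)oxy]-2-methylpropanal | O=C[C@H](C)CO[Si](C)(C)C(C)(C)C | intermediate
4 | (S)-tert-butyldimethyl[(2-methylbut-3-yn-1-yl)oxy]silane | C#C[C@H](C)CO[Si](C)(C)C(C)(C)C | intermediate
5 | (R)-but-3-yn-2-ol | C#C[C@@H](C)O | starting material
6 | (R)-4-bromobut-3-yn-2-ol | BrC#C[C@@H](C)O | intermediate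
7 | (2R,7S)-8-[(tert-butyldimethylsilyl)oxy]-7-methylocta-3,5-diyn-2-ol | CC(C)(C)[Si](C)(C)OC[C@@H](C)C#CC#C[C@@H](C)O | intermediate
8 | (2R,3Z,5Z,7S)-8-[(tert-butyldimethylsilyl)oxy]-7-methylocta-3,5-dien-2-ol | CC(C)(C)[Si](C)(C)OC[C@@H](C)/C=C\C=C/[C@@H](C)O | intermediate
9 | ethyl 2-methyl-3-oxobutanoate | CCOC(=O)C(C)C(C)=O | starting material
10 | (2R,3Z,5Z,7S)-8-[(tert-butyldimethylsilyl)oxy]-7-methylocta-3,5-dien-2-yl 2-methyl-3-oxobutanoate (C2 epimers) | CC(C)(C)[Si](C)(C)OC[C@@H](C)/C=C\C=C/[C@@H](C)OC(=O)C(C)C(C)=O | intermediate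
11 | (2R,3Z,5Z,7S)-8-hydroxy-7-methylocta-3,5-dien-2-yl 2-methyl-3-oxobutanoate (C2 epimers) | OC[C@@H](C)/C=C\C=C/[C@@H](C)OC(=O)C(C)C(C)=O | intermediate
12 | (2R,3Z,5Z,7S)-7-methyl-8-oxoocta-3,5-dien-2-yl 2-methyl-3-oxobutanoate (C2 epimers) | O=C[C@@H](C)/C=C\C=C/[C@@H](C)OC(=O)C(C)C(C)=O | intermediate
13 | (2R,3Z,5Z,7S,8E)-9-iodo-7-methylnona-3,5,8-trien-2-yl 2-methyl-3-oxobutanoate (C2 epimers) | I/C=C/[C@@H](C)/C=C\C=C/[C@@H](C)OC(=O)C(C)C(C)=O | intermediate
14 | but-3-enoic acid | C=CCC(=O)O | starting material
15 | 2-methylprop-2-en-1-ol | C=C(C)CO | starting material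
16 | 2-methylallyl but-3-enoate | C=CCC(=O)OCC(C)=C | intermediate
17 | 5-methyl-3,6-dihydro-2H-pyran-2-one | CC1=CCC(=O)OC1 | intermediate
18 | 5-methyl-3,6-dihydro-2H-pyran-2-ol (racemic) | CC1=CCC(O)OC1 | intermediate
19 | N-methoxy-N-methyl-2-(triphenylphosphoranylidene)acetamide | CON(C)C(=O)C=P(c1ccccc1)(c1ccccc1)c1ccccc1 | starting material
20 | (2E,5Z)-7-hydroxy-N-methoxy-N,6-dimethylhepta-2,5-dienamide | CON(C)C(=O)/C=C/C/C=C(/C)CO | intermediate
21 | (2E,5Z)-7-bromo-N-methoxy-N,6-dimethylhepta-2,5-dienamide | CON(C)C(=O)/C=C/C/C=C(/C)CBr | intermediate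
22 | (E)-1,2-bis(tributylstannyl)ethene | CCCC[Sn](CCCC)(CCCC)/C=C/[Sn](CCCC)(CCCC)CCCC | starting material
23 | (2E,5Z,8E)-N-methoxy-N,6-dimethyl-9-(tributylstannyl)nona-2,5,8-trienamide | CON(C)C(=O)/C=C/C/C=C(/C)C/C=C/[Sn](CCCC)(CCCC)CCCC | intermediate
24 | dilithium 1,3-dienolate (dianion) of 13 | [Li+].[Li+].I/C=C/[C@@H](C)/C=C\C=C/[C@@H](C)OC([O-])=C(C)C(=C)[O-] | intermediate
25 | (2R,3Z,5Z,7S,8E)-9-iodo-7-methylnona-3,5,8-trien-2-yl (6E,9Z,12E)-2,10-dimethyl-3,5-dioxo-13-(tributylstannyl)trideca-6,9,12-trienoate (C2 epimers) | I/C=C/[C@@H](C)/C=C\C=C/[C@@H](C)OC(=O)C(C)C(=O)CC(=O)/C=C/C/C=C(/C)C/C=C/[Sn](CCCC)(CCCC)CCCC | intermediate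
26 | (7E,10Z,13E,15E,17R,18Z,20Z,22R)-3,11,17,22-tetramethyl-1-oxacyclodocosa-7,10,13,15,18,20-hexaene-2,4,6-trione (C3 epimers) | CC1C(=O)CC(=O)/C=C/C/C=C(/C)C/C=C/C=C/[C@@H](C)/C=C\C=C/[C@@H](C)OC1=O | intermediate
27 | tricyclic cycloadduct, 6R,7S,12R,15R,16S,21R, C2 epimers (14-membered enol β-keto lactone fused at C6–C15 to the trans-fused rings A and B) | CC1=CC[C@@H]2[C@H]3/C(O)=C\C(=O)C(C)C(=O)O[C@H](C)/C=C\C=C/[C@H](C)[C@H]3C=C[C@H]2C1 | intermediate
28 | target macrolide, (2S,6R,7S,12R,15R,16S,21R): 14-membered lactone (C1–C6, C15–C21, O) with C3 ketone, C4=C5 enol and 17Z,19Z-diene, fused at C6–C15 to the trans-fused hexahydronaphthalene of ring A (C7–C12, C9=C10, methyl on C10) and ring B (C13=C14) | CC1=CC[C@@H]2[C@H]3/C(O)=C\C(=O)[C@H](C)C(=O)O[C@H](C)/C=C\C=C/[C@H](C)[C@H]3C=C[C@H]2C1 | target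

Total step count: 18.
Longest linear sequence: 11 steps (1 → 2 → 4 → 7 → 8 → 10 → 11 → 12 → 13 → 25 → 26 → 28).

Steps most likely to fail

Step 18. The enone may attack the wrong diene face, or close exo to a cis-decalin, if the macrocycle is too flexible at the temperature the thermal reaction needs. The C5 enol oxygen may also attack the lactone carbonyl across the ring, forming a pyranone and opening the macrocycle. The fallback sets out from 26: BF3·OEt2 and i-Pr2NEt in CH2Cl2 at 0 °C convert the 1,3-diketone into the macrocyclic difluoroboron diketonate F1. The dioxaborine ties up the enol oxygen, holds C3–C5 planar and makes the dienophile much more electron-poor, so the cycloaddition should run between −20 °C and room temperature to the chelated tricycle F2. NaOAc in aqueous MeOH at 50 °C then removes boron and Et3N equilibrates C2, which comes back to the route at 28.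

Step 17. Oligomerisation may compete at this ring size, zerovalent palladium may ionise the allylic β-keto ester (decarboxylative allylation) once the vinyl iodide is used up, or the acidic enol may protodestannylate the vinylstannane. The fallback closes the ring at C4–C5 instead and sets out from 13 and 23. A palladium-free coupling with Cu(O2CC4H3S) (copper thiophene-2-carboxylate) in NMP at 0 °C, at normal concentration and before any acidic diketone exists, gives the open-chain hexaene keto ester Weinreb amide F3, whose unsaturated amide is too poor a dienophile to cyclise. LiN(i-Pr)2 (2.2 equiv) in THF at −78 → −40 °C under high dilution then forms the dianion, which acylates itself on the Weinreb amide in a macrocyclic Claisen condensation; the acidic quench comes back to the route at 26.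

Step 16. Proton transfer from the doubly allylic C8 position of 23 to the dianion, or conjugate addition, may take the place of 1,2-acylation. The fallback sets out from 23: i-Bu2AlH in THF at −78 °C gives the stannyl trienal F4. This far more electrophilic aldehyde should add the dianion 24 (from 13) at −78 °C to give the δ-hydroxy β-keto ester F5, and Dess–Martin periodinane (NaHCO3, CH2Cl2, 0 °C) oxidises it, coming back to the route at 25.

Further compounds
F1 | step 18 | difluoroboron diketonate (C3/C5 dioxaborine) of macrocycle 26 | CC1C2=[O+][B-](F)(F)OC(=C2)/C=C/C/C=C(/C)C/C=C/C=C/[C@@H](C)/C=C\C=C/[C@@H](C)OC1=O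
F2 | step 18 | difluoroboron diketonate of the tricyclic cycloadduct (C2 epimers) | CC1=CC[C@@H]2[C@H]3C4=CC(=[O+][B-](F)(F)O4)C(C)C(=O)O[C@H](C)/C=C\C=C/[C@H](C)[C@H]3C=C[C@H]2C1
F3 | step 17 | open-chain hexaene: 2-methyl-3-oxobutanoate of the C21 alcohol whose chain (3Z,5Z,8E,10E,13Z,16E) ends in the N-methoxy-N-methylamide at C5 | CC(=O)C(C)C(=O)O[C@H](C)/C=C\C=C/[C@H](C)/C=C/C=C/C/C(C)=C\C/C=C/C(=O)N(C)OC
F4 | step 16 | (2E,5Z,8E)-6-methyl-9-(tributylstannyl)nona-2,5,8-trienal | O=C/C=C/C/C=C(/C)C/C=C/[Sn](CCCC)(CCCC)CCCC
F5 | step 16 | (2R,3Z,5Z,7S,8E)-9-iodo-7-methylnona-3,5,8-trien-2-yl (6E,9Z,12E)-5-hydroxy-2,10-dimethyl-3-oxo-13-(tributylstannyl)trideca-6,9,12-trienoate (C2 and C5 epimers) | I/C=C/[C@@H](C)/C=C\C=C/[C@@H](C)OC(=O)C(C)C(=O)CC(O)/C=C/C/C=C(/C)C/C=C/[Sn](CCCC)(CCCC)CCCC
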